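**Retrosynthetic overview**

1. Lactone ring B is opened at O1–C2. It is the last ring to form: the acid-freed C8a–OH closes on a methyl ester once the C3=C4 alkene is cis.
2. C4a–C4 and C5–CH2 are cut together by a three-component Catellani coupling of a C4a aryl iodide (ring A), (S)-propylene oxide and a 2-(dihydropyranonyl)acrylate, ending in a Heck reaction.
3. The feature that carries the plan: ring A is fully substituted, and in the iodide C5 holds the only aromatic hydrogen, directly ortho to C4a–I, while the C8a oxygen blocks the other ortho carbon. One palladium/norbornene cycle can therefore functionalize C5 and then C4a.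
4. Ring A comes from 2-methylresorcinol (C6 methyl, iodine, MOM ethers). Ring C (dihydropyranone) is built in its own fragment from methyl (R)-3-hydroxybutanoate and methyl acetoacetate by acylation, cyclodehydration (O1'–C6') and α-methylenation.
5. Ring order: ring A is bought, ring C closes in step 8, ring B in step 11.

Key step: step 10

Assumption: plain locants (C2–C8a) follow the coumarin numbering of the target and primed locants the dihydropyranone; the coupling product is treated as a mixture of alkene geometric isomers, because both are expected to converge in the last step.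

**Route**

Step 1
Reactants: 1 2-methylresorcinol
Product: 2 2,4-dihydroxy-3-methylbenzaldehyde
Conditions: POCl3, DMF, MeCN, 0 °C to rt; then H2O, 50 °C
Reagents that add atoms: N,N-dimethylformamide CN(C)C=O (formyl carbon); water O (formyl oxygen)
Why: Vilsmeier–Haack formylation should occur at the ring carbon ortho to one hydroxyl and para to the other, since the position between the hydroxyls is blocked by the methyl group.

Step 2
Reactants: 2 2,4-dihydroxy-3-methylbenzaldehyde
Product: 3 2,4-dimethylbenzene-1,3-diol
Conditions: H2 (3 atm), 10 % Pd/C, AcOH, HCl (cat.), rt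
Reagents that add atoms: none
Why: Catalytic hydrogenolysis of an ortho/para-hydroxy benzaldehyde proceeds through the benzylic alcohol, whose C–O bond is activated by the phenols, and should stop at the methyl group without ring reduction.

Step 3
Reactants: 3 2,4-dimethylbenzene-1,3-diol
Product: 4 4-iodo-2,6-dimethylbenzene-1,3-diol
Conditions: NIS (1.0 equiv), MeCN, 0 °C, dark
Reagents that add atoms: N-iodosuccinimide O=C1CCC(=O)N1I
Why: Electrophilic aromatic iodination should take the single free carbon that is ortho and para to the hydroxyls, the other free carbon being meta to both.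

Step 4
Reactants: 4 4-iodo-2,6-dimethylbenzene-1,3-diol
Product: 5 1-iodo-2,4-bis(methoxymethoxy)-3,5-dimethylbenzene
Conditions: NaH, MOMCl, DMF, 0 °C to rt
Reagents that add atoms: chloromethyl methyl ether COCCl
Why: Williamson-type O-alkylation of both sodium phenoxides with MOMCl is reliable even for phenols flanked by two ortho substituents, and leaves the aryl iodide untouched.

Step 5
Reactants: 6 methyl (R)-3-hydroxybutanoate
Product: 7 methyl (R)-3-[(tert-butyldimethylsilyl)oxy]butanoate
Conditions: TBSCl, imidazole, DMF, rt
Reagents that add atoms: tert-butyldimethylsilyl chloride CC(C)(C)[Si](C)(C)Cl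
Why: Imidazole-promoted silylation of the secondary alcohol breaks no bond at the stereocenter, so the (R) configuration is carried through.

Step 6
Reactants: 7 methyl (R)-3-[(tert-butyldimethylsilyl)oxy]butanoate
Product: 8 (R)-3-[(tert-butyldimethylsilyl)oxy]-N-methoxy-N-methylbutanamide
Conditions: MeNH(OMe)·HCl, i-PrMgCl, THF, −20 to 0 °C
Reagents that add atoms: N,O-dimethylhydroxylamine hydrochloride CNOC.Cl
Why: Aminolysis of the ester by the chloromagnesium amide of N,O-dimethylhydroxylamine is a standard low-temperature route to N-methoxy-N-methylamides and should not cause β-elimination of the silyloxy group.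

Step 7
Reactants: 8 (R)-3-[(tert-butyldimethylsilyl)oxy]-N-methoxy-N-methylbutanamide; 9 methyl acetoacetate
Product: 10 methyl (7R)-7-[(tert-butyldimethylsilyl)oxy]-3,5-dioxooctanoate
Conditions: 9 (2.5 equiv), NaH then n-BuLi, THF, 0 °C; add 8, −78 to 0 °C; cold aq. HCl quench
Reagents that add atoms: none
Why: The terminal carbon of the acetoacetate dianion acylates the N-methoxy-N-methylamide (Weinreb ketone synthesis), the chelated tetrahedral adduct preventing a second addition and the excess dianion absorbing the acidic product.

Step 8
Reactants: 10 methyl (7R)-7-[(tert-butyldimethylsilyl)oxy]-3,5-dioxooctanoate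
Product: 12 methyl 2-[(2R)-2-methyl-4-oxo-3,4-dihydro-2H-pyran-6-yl]acetate, via hydroxy dioxo ester 11 (not isolated)
Conditions: CF3CO2H (20 vol %), CH2Cl2, H2O (2 equiv), 0 °C to rt
Reagents that add atoms: none
Why: Acid removes the silyl group, and the freed C7 hydroxyl adds to the C3 ketone to give a six-membered hemiketal that dehydrates into conjugation with the C5 ketone (cyclodehydration of a δ-hydroxy-β-diketone), the C–O bond at the stereocenter staying intact.

Step 9
Reactants: 12 methyl 2-[(2R)-2-methyl-4-oxo-3,4-dihydro-2H-pyran-6-yl]acetate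
Product: 13 methyl 2-[(2R)-2-methyl-4-oxo-3,4-dihydro-2H-pyran-6-yl]prop-2-enoate
Conditions: (CH2O)n, K2CO3, n-Bu4NI (cat.), toluene, 60 °C; product kept as a cold BHT-stabilized solution and used at once
Reagents that add atoms: paraformaldehyde (as formaldehyde) C=O
Why: Knoevenagel-type aldol condensation with formaldehyde, as used to turn arylacetates into 2-arylacrylates, can lose water only at the CH2 between the ester and C6', so a reversible aldol addition at C5' should drain back to the desired acrylate.

Step 10
Reactants: 5 1-iodo-2,4-bis(methoxymethoxy)-3,5-dimethylbenzene; 13 methyl 2-[(2R)-2-methyl-4-oxo-3,4-dihydro-2H-pyran-6-yl]prop-2-enoate; 14 (S)-propylene oxide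
Product: 15 methyl 3-{2-[(2S)-2-hydroxypropyl]-4,6-bis(methoxymethoxy)-3,5-dimethylphenyl}-2-[(2R)-2-methyl-4-oxo-3,4-dihydro-2H-pyran-6-yl]prop-2-enoate (mixture of alkene geometric isomers)
Conditions: Pd(OAc)2 (10 mol %), XPhos (20 mol %), potassium 5-norbornene-2-carboxylate (0.5 equiv), K2CO3 (1.5 equiv), 14 (5 equiv), 13 (1.5 equiv, added in portions), NMP, 60 °C, sealed vessel
Reagents that add atoms: none
Why: Proposed new method: oxidative addition of the C4a–I bond of 5 to zerovalent palladium is followed by norbornene insertion and carbonate-assisted metalation of C5–H, the only C–H within reach, to give a five-membered palladacycle; SN2-type attack of this divalent palladium center on the CH2 carbon of 14 raises the metal to the tetravalent state, and C(sp2)–C(sp3) reductive elimination makes the C5–CH2 bond. Because C4a is then flanked by two substituents, β-carbon elimination expels the norbornene and the freed aryl divalent palladium species carbopalladates 13 at its CH2 terminus (bond C4a–C4); the only β-hydrogens available for syn elimination are those of the new benzylic CH2, which leads to the trisubstituted alkene. The closest known reaction type is the Catellani ortho-alkylation of ortho-substituted aryl iodides with epoxides terminated by Heck coupling with simple acrylates; not yet shown are metalation of a C–H bond flanked by a methyl group and a 1,1-disubstituted, doubly activated acrylate as terminator. No ring is closed and no stereocenter is created: the carbinol center comes unchanged from 14, whose stereogenic carbon keeps its C–O bond, and the pyranone center comes from 13. The step needs ortho alkylation before ipso coupling, which the C8a OMOM group secures by allowing norbornene extrusion only after C5 is substituted, helped by a large excess of 14 and portionwise dosing of 13. It also needs Heck termination to outrun closure of the new alkoxide onto C4a, for which the bulky biarylphosphine and the moderate temperature are chosen.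

Step 11
Reactants: 15 methyl 3-{2-[(2S)-2-hydroxypropyl]-4,6-bis(methoxymethoxy)-3,5-dimethylphenyl}-2-[(2R)-2-methyl-4-oxo-3,4-dihydro-2H-pyran-6-yl]prop-2-enoate
Product: 17 7-hydroxy-5-[(2S)-2-hydroxypropyl]-6,8-dimethyl-3-[(2R)-2-methyl-4-oxo-3,4-dihydro-2H-pyran-6-yl]-2H-chromen-2-one (target), via deprotected diphenol ester 16 (not isolated)
Conditions: HCl (1.5 M in MeOH), 40 °C
Reagents that add atoms: none
Why: Acidic methanolysis of the two MOM acetals frees the phenols, the push–pull alkene (electron-rich aryl donor, protonated pyranone acceptor) should rotate under acid, and the C8a hydroxyl then closes irreversibly on the ester by 6-exo-trig lactonization, so that both geometric isomers and any reversible hydroxyl adducts drain into the coumarin.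

**Compound list**

1 | 2-methylresorcinol | Cc1c(O)cccc1O | starting material
2 | 2,4-dihydroxy-3-methylbenzaldehyde | Cc1c(O)ccc(C=O)c1O | intermediate
3 | 2,4-dimethylbenzene-1,3-diol | Cc1ccc(O)c(C)c1O | intermediate
4 | 4-iodo-2,6-dimethylbenzene-1,3-diol | Cc1cc(I)c(O)c(C)c1O | intermediate
5 | 1-iodo-2,4-bis(methoxymethoxy)-3,5-dimethylbenzene | COCOc1c(C)c(OCOC)c(C)cc1I | intermediate
6 | methyl (R)-3-hydroxybutanoate | C[C@@H](O)CC(=O)OC | starting material
7 | methyl (R)-3-[(tert-butyldimethylsilyl)oxy]butanoate | C[C@@H](O[Si](C)(C)C(C)(C)C)CC(=O)OC | intermediate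
8 | (R)-3-[(tert-butyldimethylsilyl)oxy]-N-methoxy-N-methylbutanamide | C[C@@H](O[Si](C)(C)C(C)(C)C)CC(=O)N(C)OC | intermediate
9 | methyl acetoacetate | CC(=O)CC(=O)OC | starting material
10 | methyl (7R)-7-[(tert-butyldimethylsilyl)oxy]-3,5-dioxooctanoate | COC(=O)CC(=O)CC(=O)C[C@@H](C)O[Si](C)(C)C(C)(C)C | intermediate
11 | methyl (7R)-7-hydroxy-3,5-dioxooctanoate (formed in the flask) | COC(=O)CC(=O)CC(=O)C[C@@H](C)O | intermediate
12 | methyl 2-[(2R)-2-methyl-4-oxo-3,4-dihydro-2H-pyran-6-yl]acetate | COC(=O)CC1=CC(=O)C[C@@H](C)O1 | intermediate
13 | methyl 2-[(2R)-2-methyl-4-oxo-3,4-dihydro-2H-pyran-6-yl]prop-2-enoate | COC(=O)C(=C)C1=CC(=O)C[C@@H](C)O1 | intermediate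
14 | (S)-propylene oxide, (2S)-2-methyloxirane | C[C@H]1CO1 | starting material
15 | methyl 3-{2-[(2S)-2-hydroxypropyl]-4,6-bis(methoxymethoxy)-3,5-dimethylphenyl}-2-[(2R)-2-methyl-4-oxo-3,4-dihydro-2H-pyran-6-yl]prop-2-enoate (alkene geometry not fixed) | COC(=O)C(=Cc1c(C[C@H](C)O)c(C)c(OCOC)c(C)c1OCOC)C2=CC(=O)C[C@@H](C)O2 | intermediate
16 | methyl 3-{2,4-dihydroxy-6-[(2S)-2-hydroxypropyl]-3,5-dimethylphenyl}-2-[(2R)-2-methyl-4-oxo-3,4-dihydro-2H-pyran-6-yl]prop-2-enoate (formed in the flask, alkene geometry not fixed) | COC(=O)C(=Cc1c(C[C@H](C)O)c(C)c(O)c(C)c1O)C2=CC(=O)C[C@@H](C)O2 | intermediate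
17 | 7-hydroxy-5-[(2S)-2-hydroxypropyl]-6,8-dimethyl-3-[(2R)-2-methyl-4-oxo-3,4-dihydro-2H-pyran-6-yl]-2H-chromen-2-one | Cc1c(O)c(C)c2oc(=O)c(C3=CC(=O)C[C@@H](C)O3)cc2c1C[C@H](C)O | target

**Step count**

Total: 11 steps. Longest linear sequence: 7 steps (6 to 17 through steps 5, 6, 7, 8, 9, 10 and 11).

**Steps most likely to fail**

Step 10 (bears the label "Proposed new method:"). Three processes threaten it:
- Metalation of the methyl-flanked C5–H may be slower than direct insertion of the acrylate at C4a, giving ipso coupling without ortho alkylation.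
- The alkoxide released on epoxide opening may close onto C4a before the hindered alkene inserts.
- The acrylate may oligomerize under base before it is consumed.

A bridgehead-substituted norbornene would be the first variable to screen, but the fallback leaves this catalysis and uses known reaction types only. It sets out from 5 (using 14 and 12 as well) and comes back at 17. Iodine–magnesium exchange on 5 (i-PrMgCl·LiCl, THF, −20 °C) and trapping with Et2NCOCl should give N,N-diethyl-2,4-bis(methoxymethoxy)-3,5-dimethylbenzamide F1. Amide-directed ortho-lithiation at its single ortho C–H (s-BuLi, TMEDA, THF, −78 °C), then BF3·OEt2-assisted opening of 14 at the CH2 carbon, should give N,N-diethyl-2-[(2S)-2-hydroxypropyl]-4,6-bis(methoxymethoxy)-3,5-dimethylbenzamide F2. Aqueous HCl in dioxane at 90 °C should lactonize the hydroxy amide and remove both MOM groups, giving (3S)-6,8-dihydroxy-3,5,7-trimethyl-3,4-dihydro-1H-isochromen-1-one F3. Excess i-Bu2AlH (CH2Cl2, −78 °C) should reduce the lactone to the lactol (3S)-3,5,7-trimethyl-3,4-dihydro-1H-isochromene-1,6,8-triol F4, which equilibrates with the open salicylaldehyde. Knoevenagel condensation of F4 with 12 (piperidine, AcOH, EtOH, 70 °C), followed by spontaneous lactonization of the ortho phenol onto the ester, should then give 17 directly, bypassing 13 and 15.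

Step 9. The carbanion of unreacted 12 may add to the newly formed acrylate, and the acrylate may dimerize by cycloaddition when warmed or concentrated. The fallback separates C–C bond formation from alkene release; it sets out from 12 and comes back at 13. Aminomethylation of 12 with dimethylmethyleneammonium iodide (CH2Cl2, rt; vinylogous Mannich reaction through the dienol) should give the storable methyl 3-(dimethylamino)-2-[(2R)-2-methyl-4-oxo-3,4-dihydro-2H-pyran-6-yl]propanoate F5. MeI in acetone should convert it into 3-methoxy-N,N,N-trimethyl-2-[(2R)-2-methyl-4-oxo-3,4-dihydro-2H-pyran-6-yl]-3-oxopropan-1-aminium iodide F6. Cold aqueous NaHCO3/CH2Cl2 should then release 13 by Hofmann-type β-elimination immediately before step 10.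

Step 11. Geometric isomerization may stay incomplete, so that the isomer with the aryl group trans to the ester cannot lactonize; prolonged acid may also open and re-close the dihydropyranone, eroding the configuration at C2'. The fallback removes the alkene before lactonization and restores it afterwards; it sets out from 15 and comes back at 17. Catalytic DBU in CH2Cl2 should close the side-chain hydroxyl onto the activated alkene (oxa-Michael addition) to give methyl 2-[(3S)-6,8-bis(methoxymethoxy)-3,5,7-trimethyl-3,4-dihydro-1H-isochromen-1-yl]-2-[(2R)-2-methyl-4-oxo-3,4-dihydro-2H-pyran-6-yl]acetate F7, as a diastereomer mixture without alkene geometry. HCl in MeOH should remove the MOM groups and let the ortho phenol lactonize freely to the bridged dihydrocoumarin F8: 7-hydroxy-6,8-dimethyl-3-[(2R)-2-methyl-4-oxo-3,4-dihydro-2H-pyran-6-yl]-3,4-dihydrocoumarin with C4 and C5 joined by an O–CH(CH3)–CH2 bridge, (S) at the bridge carbon. DBU in THF should then expel the bridging oxygen from C4 by E1cB elimination; the new C3=C4 bond lies inside the lactone ring and can only be cis, giving 17.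

**Further compounds**

F1 | step 10 | N,N-diethyl-2,4-bis(methoxymethoxy)-3,5-dimethylbenzamide | CCN(CC)C(=O)c1cc(C)c(OCOC)c(C)c1OCOC
F2 | step 10 | N,N-diethyl-2-[(2S)-2-hydroxypropyl]-4,6-bis(methoxymethoxy)-3,5-dimethylbenzamide | CCN(CC)C(=O)c1c(C[C@H](C)O)c(C)c(OCOC)c(C)c1OCOC
F3 | step 10 | (3S)-6,8-dihydroxy-3,5,7-trimethyl-3,4-dihydro-1H-isochromen-1-one | C[C@H]1Cc2c(C)c(O)c(C)c(O)c2C(=O)O1
F4 | step 10 | (3S)-3,5,7-trimethyl-3,4-dihydro-1H-isochromene-1,6,8-triol (lactol, anomer mixture) | C[C@H]1Cc2c(C)c(O)c(C)c(O)c2C(O)O1
F5 | step 9 | methyl 3-(dimethylamino)-2-[(2R)-2-methyl-4-oxo-3,4-dihydro-2H-pyran-6-yl]propanoate | COC(=O)C(CN(C)C)C1=CC(=O)C[C@@H](C)O1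
F6 | step 9 | 3-methoxy-N,N,N-trimethyl-2-[(2R)-2-methyl-4-oxo-3,4-dihydro-2H-pyran-6-yl]-3-oxopropan-1-aminium iodide | COC(=O)C(C[N+](C)(C)C)C1=CC(=O)C[C@@H](C)O1.[I-]
F7 | step 11 | methyl 2-[(3S)-6,8-bis(methoxymethoxy)-3,5,7-trimethyl-3,4-dihydro-1H-isochromen-1-yl]-2-[(2R)-2-methyl-4-oxo-3,4-dihydro-2H-pyran-6-yl]acetate (diastereomer mixture) | COC(=O)C(C1O[C@@H](C)Cc2c(C)c(OCOC)c(C)c(OCOC)c12)C3=CC(=O)C[C@@H](C)O3
F8 | step 11 | 7-hydroxy-6,8-dimethyl-3-[(2R)-2-methyl-4-oxo-3,4-dihydro-2H-pyran-6-yl]-3,4-dihydrocoumarin with C4 and C5 joined by an O–CH(CH3)–CH2 bridge, (S) at the bridge carbon (diastereomer mixture) | O=C1Oc2c(C)c(O)c(C)c3c2C(O[C@@H](C)C3)C1C4=CC(=O)C[C@@H](C)O4
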